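**Plan**

- Retrosynthesis removes the silyl group from O3, then cuts C2′–C3′ of ring A (as its alkene, by ring-closing metathesis), the C4′–Cl and C5′–Br bonds (bromochlorination of a Z-allylic alcohol), the C4′=C5′ alkene and the two vinyl groups, the C3–OH bond, and last the O1–C6 bond of the pyran, which leaves (−)-α-bisabolol.
- Forward, the pyran ring is closed first (6-endo selenoetherification, selenoxide elimination). The cyclohexene of bisabolol is then opened by ozonolysis and C3 is hydroxylated. One arm is cut down to a vinyl group, the other is rebuilt as a Z-2-methylallylic alcohol and halogenated in open-chain form. Ring A is closed last by metathesis and then saturated.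
- Enabling feature: in ring A, C2′ and C3′ are unsubstituted CH2 carbons between the stereocentres C1′ and C4′. The C2′–C3′ bond can therefore be made as an alkene from vinyl groups on C1′ and C4′ without touching the all-equatorial C1′/C4′/C5′ pattern, which trans-diaxial BrCl addition to the intact cyclohexene cannot give.
- Stereochemistry: C2 and C1′ come from (−)-α-bisabolol. C3 comes from the SeO2 ene/[2,3] sequence anti to the axial C2 methyl group. C4′ and C5′ come from the Z-alkene geometry (Still–Gennari), anti addition, and face control by a chiral titanium Schiff-base catalyst.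

Key step: step 13

Assumption: the Schiff-base ligand of step 10 is taken as the enantiomer that converts a (Z)-2-methylalk-2-en-1-ol into the (2S,3S)-3-bromo-2-chloro alcohol; the antipode is equally accessible, so the sense would be fixed on a model alcohol.

**Route**

Step 1
Reactants: 1 (−)-α-bisabolol; 2 phenylselenyl chloride
Product: 3 6-endo selenoether (3R,6S)-2,2,6-trimethyl-6-[(1S)-4-methylcyclohex-3-en-1-yl]-3-(phenylselanyl)oxane
Conditions: PhSeCl, CH2Cl2, −78 → 25 °C
Reagents that add atoms: phenylselenyl chloride (2) Cl[Se]c1ccccc1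
Why: Phenylselenoetherification, in which the seleniranium ion of the side-chain alkene is opened by the tertiary hydroxyl at the dimethyl-substituted carbon through a chair transition state, the HCl set free equilibrates any kinetic 5-exo tetrahydrofuran to the Markovnikov 6-endo ether, capture at the ring alkene would need a boat-shaped bridged transition state, and the new selenium-bearing centre is erased in step 2.

Step 2
Reactants: 3 6-endo selenoether
Product: 5 diene (2S)-2,6,6-trimethyl-2-[(1S)-4-methylcyclohex-3-en-1-yl]-3,6-dihydro-2H-pyran, via selenoxide 4 (not isolated)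
Conditions: mCPBA (1.0 equiv), CH2Cl2, −78 °C; then i-Pr2NH, 25 °C
Reagents that add atoms: none
Why: Selenoxide syn-elimination, in which selenium is oxidised at −78 °C well before either alkene is epoxidised and the selenoxide can eliminate only toward C4 because C6 is quaternary, so the C4=C5 alkene should form without touching C2 or C1′.

Step 3
Reactants: 5 diene
Product: 7 keto acetal (5S)-7,7-dimethoxy-5-[(2S)-2,6,6-trimethyl-3,6-dihydro-2H-pyran-2-yl]heptan-2-one, via keto aldehyde 6 (not isolated)
Conditions: O3, pyridine, CH2Cl2, −78 °C (Sudan Red 7B end point); then HC(OMe)3, CeCl3·7H2O, MeOH, 25 °C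
Reagents that add atoms: ozone [O-][O+]=O; methanol CO
Why: Chemoselective ozonolysis with pyridine as in-flask reductant (the trisubstituted ring alkene is more electron-rich than the cis-disubstituted pyran alkene, which is slowed by its allylic oxygen and the flanking gem-dimethyl group) followed by CeCl3-promoted acetalisation, which is selective for the aldehyde over the methyl ketone.

Step 4
Reactants: 7 keto acetal
Product: 8 allylic alcohol (5S)-5-[(2R,3R)-3-hydroxy-2,6,6-trimethyl-3,6-dihydro-2H-pyran-2-yl]-7,7-dimethoxyheptan-2-one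
Conditions: SeO2 (0.5 equiv), t-BuOOH (anhydrous), CH2Cl2, 25 °C
Reagents that add atoms: selenium dioxide O=[Se]=O; tert-butyl hydroperoxide CC(C)(C)OO
Why: SeO2 allylic hydroxylation (ene reaction then [2,3]-sigmatropic shift), for which the pyran alkene is the only alkene present and C3 its only allylic CH2, the methyl ketone and acetal being inert at room temperature, with selenium adding at C5 and oxygen returning to C3 on the face opposite the axial C2 methyl group, which sets (3R).

Step 5
Reactants: 8 allylic alcohol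
Product: 9 silyl ether (5S)-5-[(2R,3R)-3-{[tert-butyl(dimethyl)silyl]oxy}-2,6,6-trimethyl-3,6-dihydro-2H-pyran-2-yl]-7,7-dimethoxyheptan-2-one
Conditions: t-BuMe2SiCl, imidazole, DMAP, DMF, 40 °C
Reagents that add atoms: tert-butyldimethylsilyl chloride CC(C)(C)[Si](C)(C)Cl
Why: Silylation under conditions that neither enolise the ketone nor cleave the acetal, giving an ether that hides the secondary allylic alcohol from hypobromite, the aluminium hydride and the titanium catalyst and later shields the pyran alkene.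

Step 6
Reactants: 9 silyl ether
Product: 10 acid (4S)-4-[(2R,3R)-3-{[tert-butyl(dimethyl)silyl]oxy}-2,6,6-trimethyl-3,6-dihydro-2H-pyran-2-yl]-6,6-dimethoxyhexanoic acid
Conditions: Br2, NaOH, dioxane/H2O, 0 °C; then Na2SO3, NaH2PO4 (pH 5)
Reagents that add atoms: sodium hydroxide [Na+].[OH-]
Why: Haloform reaction, in which exhaustive bromination of the methyl group and hydroxide cleavage convert the methyl ketone into the carboxylic acid under basic conditions that leave the acetal, the silyl ether and the hindered pyran alkene alone.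

Step 7
Reactants: 10 acid
Product: 12 vinyl aldehyde (3R)-3-[(2R,3R)-3-{[tert-butyl(dimethyl)silyl]oxy}-2,6,6-trimethyl-3,6-dihydro-2H-pyran-2-yl]pent-4-enal, via vinyl acetal 11 (not isolated)
Conditions: Pb(OAc)4, Cu(OAc)2 (cat.), pyridine, benzene, 80 °C; then AcOH/H2O/THF, 25 °C
Reagents that add atoms: water O
Why: Kochi oxidative decarboxylation, in which the primary C3′ radical left after loss of CO2 is oxidised by divalent copper to the terminal alkene faster than it can add to the hindered pyran alkene (no enoate is yet present to trap it), after which dilute acetic acid unmasks the aldehyde without ionising the allylic tertiary ether.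

Step 8
Reactants: 12 vinyl aldehyde; 13 methyl 2-[bis(2,2,2-trifluoroethoxy)phosphoryl]propanoate
Product: 14 Z-enoate methyl (2Z,5R)-5-[(2R,3R)-3-{[tert-butyl(dimethyl)silyl]oxy}-2,6,6-trimethyl-3,6-dihydro-2H-pyran-2-yl]-2-methylhepta-2,6-dienoate
Conditions: 13, KN(SiMe3)2, 18-crown-6, THF, −78 °C
Reagents that add atoms: methyl 2-[bis(2,2,2-trifluoroethoxy)phosphoryl]propanoate (13) COC(=O)C(C)P(=O)(OCC(F)(F)F)OCC(F)(F)F
Why: Still–Gennari olefination, in which the electron-poor bis(trifluoroethyl) phosphonate under dissociating conditions collapses through the kinetic oxaphosphetane and should give the Z-trisubstituted enoate that the later anti addition requires.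

Step 9
Reactants: 14 Z-enoate
Product: 15 Z-allylic alcohol (2Z,5R)-5-[(2R,3R)-3-{[tert-butyl(dimethyl)silyl]oxy}-2,6,6-trimethyl-3,6-dihydro-2H-pyran-2-yl]-2-methylhepta-2,6-dien-1-ol
Conditions: i-Bu2AlH, CH2Cl2, −78 °C; aqueous potassium sodium tartrate
Reagents that add atoms: none
Why: 1,2-Reduction of the enoate by i-Bu2AlH at −78 °C, which delivers two hydrides to the carbonyl and leaves the alkenes, their geometry and the silyl ether untouched.

Step 10
Reactants: 15 Z-allylic alcohol
Product: 16 bromochloro alcohol (2S,3S,5R)-3-bromo-2-chloro-5-[(2R,3R)-3-{[tert-butyl(dimethyl)silyl]oxy}-2,6,6-trimethyl-3,6-dihydro-2H-pyran-2-yl]-2-methylhept-6-en-1-ol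
Conditions: NBS, ClTi(OiPr)3, chiral tridentate Schiff-base ligand (20 mol%), hexane, −20 °C
Reagents that add atoms: N-bromosuccinimide O=C1CCC(=O)N1Br; chlorotitanium triisopropoxide CC(C)O[Ti](Cl)(OC(C)C)OC(C)C
Why: Catalytic enantioselective bromochlorination of an allylic alcohol, in which the titanium-bound alkoxide holds the Z-alkene in the chiral pocket, NBS delivers bromine to one face at C5′ and titanium-bound chloride opens the bromonium ion anti at the tertiary carbon C4′, so the alkene geometry fixes the relative and the ligand the absolute configuration (4′S,5′S) while the unactivated vinyl and pyran alkenes stay out.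

Step 11
Reactants: 16 bromochloro alcohol
Product: 17 aldehyde (2S,3S,5R)-3-bromo-2-chloro-5-[(2R,3R)-3-{[tert-butyl(dimethyl)silyl]oxy}-2,6,6-trimethyl-3,6-dihydro-2H-pyran-2-yl]-2-methylhept-6-enal
Conditions: Dess–Martin periodinane, NaHCO3, CH2Cl2, 0 → 25 °C
Reagents that add atoms: none
Why: Dess–Martin oxidation under buffered neutral conditions, giving an aldehyde without an α-hydrogen so that neither epimerisation nor enolate-driven loss of HBr is possible.

Step 12
Reactants: 17 aldehyde; 18 methyltriphenylphosphonium bromide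
Product: 19 triene tert-butyl{[(2R,3R)-2-[(3R,5S,6S)-5-bromo-6-chloro-6-methylocta-1,7-dien-3-yl]-2,6,6-trimethyl-3,6-dihydro-2H-pyran-3-yl]oxy}dimethylsilane
Conditions: 18, KN(SiMe3)2, THF, 0 °C; then 17, −78 → 0 °C
Reagents that add atoms: methyltriphenylphosphonium bromide (18) C[P+](c1ccccc1)(c1ccccc1)c1ccccc1.[Br-]
Why: Wittig methylenation with the non-stabilised ylide at low temperature, where [2+2] addition to the aldehyde should outrun attack at the hindered halides and gives the tertiary allylic chloride.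

Step 13
Reactants: 19 triene
Product: 20 cyclohexene tert-butyl{[(2R,3R)-2-[(1R,4S,5S)-5-bromo-4-chloro-4-methylcyclohex-2-en-1-yl]-2,6,6-trimethyl-3,6-dihydro-2H-pyran-3-yl]oxy}dimethylsilane
Conditions: second-generation Grubbs catalyst (5 mol%), CH2Cl2 (0.005 M), 40 °C, argon sparge
Reagents that add atoms: none
Why: Alkene metathesis by the Chauvin mechanism: the ruthenium benzylidene exchanges onto the less hindered C1′ vinyl group, the new alkylidene adds [2+2] to the vinyl group on C4′, and cycloreversion of the ruthenacyclobutane releases ethene and the C2′=C3′ alkene. The closest known reaction type is ring-closing metathesis to cyclohexenes that carry an allylic quaternary, halogen-bearing carbon. Ring A closes as a six-membered carbocycle by joining the two terminal alkene carbons C2′ and C3′, driven by the strain-free ring size and the loss of ethene. No stereocentre is formed, so C1′, C4′ and C5′ keep the configurations fixed by bisabolol and by step 10. The step needs chemoselectivity for the two monosubstituted alkenes, which the substrate secures because the pyran alkene is cis-disubstituted, sits between the quaternary C6 and the silyloxy-bearing C3, and cannot reach either vinyl group in an unstrained ring. It also needs the tertiary allylic chloride to survive, which a neutral ruthenium carbene at 40 °C should allow.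

Step 14
Reactants: 20 cyclohexene
Product: 21 cyclohexane tert-butyl{[(2R,3R)-2-[(1S,3S,4S)-3-bromo-4-chloro-4-methylcyclohexyl]-2,6,6-trimethyl-3,6-dihydro-2H-pyran-3-yl]oxy}dimethylsilane
Conditions: 2-O2NC6H4SO2NHNH2, Et3N, CH2Cl2, 25 °C
Reagents that add atoms: none
Why: Diimide reduction (concerted syn transfer of two hydrogens, no carbon–halogen hydrogenolysis), selective because the ring A alkene has an open face syn to the C1′ hydrogen whereas the pyran alkene is screened on one face by the syn-axial C2 and C6 methyl groups and on the other by the pseudoaxial silyloxy group at C3.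

Step 15
Reactants: 21 cyclohexane
Product: 22 target (2R,3R)-2-[(1S,3S,4S)-3-bromo-4-chloro-4-methylcyclohexyl]-2,6,6-trimethyl-3,6-dihydro-2H-pyran-3-ol
Conditions: HF·pyridine, pyridine, THF, 0 → 25 °C
Reagents that add atoms: none
Why: Fluoride cleavage of the silyl ether with buffered HF·pyridine, which is not basic enough to eliminate HBr or HCl from the all-equatorial ring A.

**Compound list**

1 | (−)-α-bisabolol, (2S)-6-methyl-2-[(1S)-4-methylcyclohex-3-en-1-yl]hept-5-en-2-ol | CC(C)=CCC[C@@](C)([C@H]1CCC(C)=CC1)O | starting material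
2 | phenylselenyl chloride | Cl[Se]c1ccccc1 | starting material
3 | (3R,6S)-2,2,6-trimethyl-6-[(1S)-4-methylcyclohex-3-en-1-yl]-3-(phenylselanyl)oxane (selenium-bearing centre drawn as the expected epimer) | CC1(C)[C@H]([Se]c2ccccc2)CC[C@@](C)([C@H]3CCC(C)=CC3)O1 | intermediate
4 | Se-oxide of 3 (both configurations at selenium) | CC1(C)[C@H]([Se](=O)c2ccccc2)CC[C@@](C)([C@H]3CCC(C)=CC3)O1 | intermediate (not isolated)
5 | (2S)-2,6,6-trimethyl-2-[(1S)-4-methylcyclohex-3-en-1-yl]-3,6-dihydro-2H-pyran | CC1(C)C=CC[C@@](C)([C@H]2CCC(C)=CC2)O1 | intermediate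
6 | (3S)-6-oxo-3-[(2S)-2,6,6-trimethyl-3,6-dihydro-2H-pyran-2-yl]heptanal | CC1(C)C=CC[C@@](C)([C@H](CC=O)CCC(C)=O)O1 | intermediate (not isolated)
7 | (5S)-7,7-dimethoxy-5-[(2S)-2,6,6-trimethyl-3,6-dihydro-2H-pyran-2-yl]heptan-2-one | CC1(C)C=CC[C@@](C)([C@H](CC(OC)OC)CCC(C)=O)O1 | intermediate
8 | (5S)-5-[(2R,3R)-3-hydroxy-2,6,6-trimethyl-3,6-dihydro-2H-pyran-2-yl]-7,7-dimethoxyheptan-2-one | CC1(C)C=C[C@@H](O)[C@@](C)([C@H](CC(OC)OC)CCC(C)=O)O1 | intermediate
9 | (5S)-5-[(2R,3R)-3-{[tert-butyl(dimethyl)silyl]oxy}-2,6,6-trimethyl-3,6-dihydro-2H-pyran-2-yl]-7,7-dimethoxyheptan-2-one | CC1(C)C=C[C@@H](O[Si](C)(C)C(C)(C)C)[C@@](C)([C@H](CC(OC)OC)CCC(C)=O)O1 | intermediate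
10 | (4S)-4-[(2R,3R)-3-{[tert-butyl(dimethyl)silyl]oxy}-2,6,6-trimethyl-3,6-dihydro-2H-pyran-2-yl]-6,6-dimethoxyhexanoic acid | CC1(C)C=C[C@@H](O[Si](C)(C)C(C)(C)C)[C@@](C)([C@H](CC(OC)OC)CCC(=O)O)O1 | intermediate
11 | tert-butyl{[(2R,3R)-2-[(3R)-5,5-dimethoxypent-1-en-3-yl]-2,6,6-trimethyl-3,6-dihydro-2H-pyran-3-yl]oxy}dimethylsilane | CC1(C)C=C[C@@H](O[Si](C)(C)C(C)(C)C)[C@@](C)([C@H](CC(OC)OC)C=C)O1 | intermediate (not isolated)
12 | (3R)-3-[(2R,3R)-3-{[tert-butyl(dimethyl)silyl]oxy}-2,6,6-trimethyl-3,6-dihydro-2H-pyran-2-yl]pent-4-enal | CC1(C)C=C[C@@H](O[Si](C)(C)C(C)(C)C)[C@@](C)([C@H](CC=O)C=C)O1 | intermediate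
13 | methyl 2-[bis(2,2,2-trifluoroethoxy)phosphoryl]propanoate | COC(=O)C(C)P(=O)(OCC(F)(F)F)OCC(F)(F)F | starting material
14 | methyl (2Z,5R)-5-[(2R,3R)-3-{[tert-butyl(dimethyl)silyl]oxy}-2,6,6-trimethyl-3,6-dihydro-2H-pyran-2-yl]-2-methylhepta-2,6-dienoate | CC1(C)C=C[C@@H](O[Si](C)(C)C(C)(C)C)[C@@](C)([C@H](C/C=C(/C)C(=O)OC)C=C)O1 | intermediate
15 | (2Z,5R)-5-[(2R,3R)-3-{[tert-butyl(dimethyl)silyl]oxy}-2,6,6-trimethyl-3,6-dihydro-2H-pyran-2-yl]-2-methylhepta-2,6-dien-1-ol | CC1(C)C=C[C@@H](O[Si](C)(C)C(C)(C)C)[C@@](C)([C@H](C/C=C(/C)CO)C=C)O1 | intermediate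
16 | (2S,3S,5R)-3-bromo-2-chloro-5-[(2R,3R)-3-{[tert-butyl(dimethyl)silyl]oxy}-2,6,6-trimethyl-3,6-dihydro-2H-pyran-2-yl]-2-methylhept-6-en-1-ol | CC1(C)C=C[C@@H](O[Si](C)(C)C(C)(C)C)[C@@](C)([C@H](C[C@H](Br)[C@@](C)(Cl)CO)C=C)O1 | intermediate
17 | (2S,3S,5R)-3-bromo-2-chloro-5-[(2R,3R)-3-{[tert-butyl(dimethyl)silyl]oxy}-2,6,6-trimethyl-3,6-dihydro-2H-pyran-2-yl]-2-methylhept-6-enal | CC1(C)C=C[C@@H](O[Si](C)(C)C(C)(C)C)[C@@](C)([C@H](C[C@H](Br)[C@@](C)(Cl)C=O)C=C)O1 | intermediate
18 | methyltriphenylphosphonium bromide | C[P+](c1ccccc1)(c1ccccc1)c1ccccc1.[Br-] | starting material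
19 | tert-butyl{[(2R,3R)-2-[(3R,5S,6S)-5-bromo-6-chloro-6-methylocta-1,7-dien-3-yl]-2,6,6-trimethyl-3,6-dihydro-2H-pyran-3-yl]oxy}dimethylsilane | CC1(C)C=C[C@@H](O[Si](C)(C)C(C)(C)C)[C@@](C)([C@H](C[C@H](Br)[C@@](C)(Cl)C=C)C=C)O1 | intermediate
20 | tert-butyl{[(2R,3R)-2-[(1R,4S,5S)-5-bromo-4-chloro-4-methylcyclohex-2-en-1-yl]-2,6,6-trimethyl-3,6-dihydro-2H-pyran-3-yl]oxy}dimethylsilane | CC1(C)C=C[C@@H](O[Si](C)(C)C(C)(C)C)[C@@](C)([C@H]2C=C[C@](C)(Cl)[C@@H](Br)C2)O1 | intermediate
21 | tert-butyl{[(2R,3R)-2-[(1S,3S,4S)-3-bromo-4-chloro-4-methylcyclohexyl]-2,6,6-trimethyl-3,6-dihydro-2H-pyran-3-yl]oxy}dimethylsilane | CC1(C)C=C[C@@H](O[Si](C)(C)C(C)(C)C)[C@@](C)([C@H]2CC[C@](C)(Cl)[C@@H](Br)C2)O1 | intermediate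
22 | (2R,3R)-2-[(1S,3S,4S)-3-bromo-4-chloro-4-methylcyclohexyl]-2,6,6-trimethyl-3,6-dihydro-2H-pyran-3-ol | CC1(C)C=C[C@@H](O)[C@@](C)([C@H]2CC[C@](C)(Cl)[C@@H](Br)C2)O1 | target

**Step count**

Total: 15 steps. Longest linear sequence: 15 steps (1 → 22).

**Steps most likely to fail**

Step 10. The titanium complex may discriminate the two faces of a Z-trisubstituted allylic alcohol poorly, so that both anti adducts form, or chloride may open the bromonium ion at C5′ instead of C4′. The fallback sets out from 15 and comes back at 16, building the two carbon–halogen bonds one at a time from an epoxide. Sharpless asymmetric epoxidation (Ti(OiPr)4, L-(+)-diethyl tartrate, t-BuOOH, CH2Cl2, −20 °C) should give the (2S,3R)-epoxy alcohol F1. Opening at C5′ with bromide under chelation control (Ti(OiPr)4, Et2NH·HBr) proceeds with inversion to the bromo diol F2. The primary hydroxyl is silylated (Et3SiCl, imidazole) to the triethylsilyl ether F3. The tertiary hydroxyl is then replaced by chloride with retention (1-chloro-N,N,2-trimethylprop-1-en-1-amine, CH2Cl2, 0 °C), because the anti bromine closes to a bromonium ion that chloride reopens at the tertiary carbon, giving the bromochloride silyl ether F4. Removal of the primary triethylsilyl group (PPTS, MeOH, 0 °C) returns to 16.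

Step 4. Selenium must bond to C5 next to the quaternary C6, so the ene step may be slow, and over-oxidation to the enone or acetal hydrolysis by selenous acid may overtake it. The fallback sets out from 7 and comes back at 8, replacing the ene pathway with a radical allylic acyloxylation (Kharasch–Sosnovsky). CuBr (cat.) and tert-butyl perbenzoate in benzene at 70 °C abstract the only allylic hydrogen, and the allyl–copper intermediate forms the C–O bond at the less hindered C3 terminus, anti to the axial C2 methyl group, giving the allylic benzoate F5. Methanolysis (K2CO3, MeOH) then gives 8.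

Step 14. Chemoselectivity may be lost if the silyloxy group screens the β face of the pyran alkene less well than expected, so that diimide reduces both alkenes. The fallback sets out from 20 and ends at 22, hiding the pyran alkene as an epoxide during the reduction. HF·pyridine gives the dienol F6. Hydroxyl-directed epoxidation (VO(acac)2, t-BuOOH, CH2Cl2) touches only the allylic-alcohol alkene and gives the syn epoxy alcohol F7. Diimide then has only the ring A alkene to reduce and gives the epoxy alcohol F8. Stereospecific deoxygenation (Ph3P=Se, CF3CO2H, CH2Cl2) restores the C4=C5 alkene and gives 22.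

**Further compounds**

F1 | step 10 | {(2S,3R)-3-[(2R)-2-{(2R,3R)-3-[tert-butyl(dimethyl)silyl]oxy-2,6,6-trimethyl-3,6-dihydro-2H-pyran-2-yl}but-3-en-1-yl]-2-methyloxiran-2-yl}methanol | CC1(C)C=C[C@@H](O[Si](C)(C)C(C)(C)C)[C@@](C)([C@H](C[C@@H]2[C@](C)(CO)O2)C=C)O1
F2 | step 10 | (2S,3S,5R)-3-bromo-5-[(2R,3R)-3-{[tert-butyl(dimethyl)silyl]oxy}-2,6,6-trimethyl-3,6-dihydro-2H-pyran-2-yl]-2-methylhept-6-ene-1,2-diol | CC1(C)C=C[C@@H](O[Si](C)(C)C(C)(C)C)[C@@](C)([C@H](C[C@H](Br)[C@@](C)(O)CO)C=C)O1
F3 | step 10 | 1-O-triethylsilyl ether of F2 | CC1(C)C=C[C@@H](O[Si](C)(C)C(C)(C)C)[C@@](C)([C@H](C[C@H](Br)[C@@](C)(O)CO[Si](CC)(CC)CC)C=C)O1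
F4 | step 10 | triethylsilyl ether of 16 | CC1(C)C=C[C@@H](O[Si](C)(C)C(C)(C)C)[C@@](C)([C@H](C[C@H](Br)[C@@](C)(Cl)CO[Si](CC)(CC)CC)C=C)O1
F5 | step 4 | (2R,3R)-2-[(3S)-1,1-dimethoxy-6-oxoheptan-3-yl]-2,6,6-trimethyl-3,6-dihydro-2H-pyran-3-yl benzoate | CC1(C)C=C[C@@H](OC(=O)c2ccccc2)[C@@](C)([C@H](CC(OC)OC)CCC(C)=O)O1
F6 | step 14 | (2R,3R)-2-[(1R,4S,5S)-5-bromo-4-chloro-4-methylcyclohex-2-en-1-yl]-2,6,6-trimethyl-3,6-dihydro-2H-pyran-3-ol | CC1(C)C=C[C@@H](O)[C@@](C)([C@H]2C=C[C@](C)(Cl)[C@@H](Br)C2)O1
F7 | step 14 | 4,5-epoxide of F6, oxirane syn to the C3 hydroxyl | CC1(C)[C@H]2O[C@H]2[C@@H](O)[C@@](C)([C@H]3C=C[C@](C)(Cl)[C@@H](Br)C3)O1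
F8 | step 14 | 4,5-epoxide of 22, oxirane syn to the C3 hydroxyl | CC1(C)[C@H]2O[C@H]2[C@@H](O)[C@@](C)([C@H]3CC[C@](C)(Cl)[C@@H](Br)C3)O1
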